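**Retrosynthetic overview**

- Ring C is formed last, at the C4–C4a bond. The C4 ketone of the target sits on C4a of ring A, ortho to the ring C ether oxygen O1, so a carbanion at C4a (from a bromide) can be acylated by a C4 N-methoxy-N-methyl amide carried on the preformed O1–C2–C3 chain.
- The O1–C2 bond is made before that by opening a (2R,3S)-trans-glycidic Weinreb amide at its benzylic carbon with a 6-bromo-2-prenyl-3-silyloxyphenoxide. Inversion gives C2; the oxirane carbon next to the carbonyl becomes C3 unchanged.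
- The oxirane comes from nucleophilic epoxidation of the ring B cinnamoyl imidazole under La(O-iPr)3/(S)-BINOL control, which leaves the prenyl olefin alone. The cinnamic acid comes from 4-hydroxybenzaldehyde by C-prenylation and Doebner condensation.
- The ring A phenol comes from 4-bromoresorcinol. The bromine first blocks one ortho carbon, so that a Claisen shift places the prenyl group between the two oxygens, and later serves as the lithium handle.
- Rings A and B are bought as arenes. The phenols travel as triisopropylsilyl (TIPS) ethers and the C3 hydroxyl as a tert-butyldimethylsilyl (TBS) ether; buffered fluoride removes all three at the end.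

Key step: step 11

Remark: ring A is bought as 4-bromoresorcinol instead of resorcinol, and TIPS replaces TBS on the two phenols because aryl TBS ethers would be scrambled by phenoxide and carbonate in step 9. "Prenyl" means 3-methylbut-2-en-1-yl throughout.

**Step 1**
Reactants: 1 4-hydroxybenzaldehyde; 2 prenyl bromide
Product: 3 4-hydroxy-3-(3-methylbut-2-en-1-yl)benzaldehyde
Conditions: KOH (aq), rt
Reagents that add atoms: none
Why: ortho C-alkylation of a phenoxide in water, where solvation of the oxygen favours attack through the ring carbon; the para position carries the formyl group, so the prenyl group can only enter ortho to the hydroxyl.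

**Step 2**
Reactants: 3 4-hydroxy-3-(3-methylbut-2-en-1-yl)benzaldehyde
Product: 4 3-(3-methylbut-2-en-1-yl)-4-(triisopropylsilyloxy)benzaldehyde
Conditions: TIPSCl, imidazole, DMF, rt
Reagents that add atoms: chlorotriisopropylsilane, CC(C)[Si](Cl)(C(C)C)C(C)C
Why: imidazole-promoted silylation of the phenol; the bulky TIPS ether should withstand the amine, carbonate and organolithium conditions that follow.

**Step 3**
Reactants: 4 3-(3-methylbut-2-en-1-yl)-4-(triisopropylsilyloxy)benzaldehyde; 5 malonic acid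
Product: 7 (E)-3-[3-(3-methylbut-2-en-1-yl)-4-(triisopropylsilyloxy)phenyl]prop-2-enoic acid, via arylidenemalonic acid 6 (not isolated)
Conditions: pyridine, piperidine (cat.), 80 °C
Reagents that add atoms: none
Why: Knoevenagel condensation with decarboxylation (Doebner modification) should give the E-cinnamic acid, the thermodynamically preferred olefin; the prenyl group takes no part.

**Step 4**
Reactants: 7 (E)-3-[3-(3-methylbut-2-en-1-yl)-4-(triisopropylsilyloxy)phenyl]prop-2-enoic acid
Product: 8 (E)-1-(imidazol-1-yl)-3-[3-(3-methylbut-2-en-1-yl)-4-(triisopropylsilyloxy)phenyl]prop-2-en-1-one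
Conditions: CDI, THF, rt
Reagents that add atoms: 1,1'-carbonyldiimidazole, O=C(n1ccnc1)n1ccnc1
Why: activation of the acid with carbonyldiimidazole, driven by loss of CO2, should give the N-acyl imidazole, an ester-type Michael acceptor suited to nucleophilic epoxidation.

**Step 5**
Reactants: 8 (E)-1-(imidazol-1-yl)-3-[3-(3-methylbut-2-en-1-yl)-4-(triisopropylsilyloxy)phenyl]prop-2-en-1-one
Product: 11 (2R,3S)-N-methoxy-N-methyl-3-[3-(3-methylbut-2-en-1-yl)-4-(triisopropylsilyloxy)phenyl]oxirane-2-carboxamide, via epoxy acyl imidazole 9 (not isolated), via epoxy peroxy ester 10 (not isolated)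
Conditions: La(O-iPr)3, (S)-BINOL, Ph3As=O (1:1:1, 10 mol %), TBHP (decane), MS 4Å, THF, rt; then MeNH(OMe)·HCl, Et3N, rt
Reagents that add atoms: tert-butyl hydroperoxide, CC(C)(C)OO; N,O-dimethylhydroxylamine hydrochloride, CNOC.Cl
Why: catalytic asymmetric nucleophilic (Weitz–Scheffer type) epoxidation of an α,β-unsaturated acyl imidazole, in which the tert-butyl peroxide anion bound to the La(O-iPr)3/(S)-BINOL/Ph3As=O catalyst adds to the β-carbon from the face set by (S)-BINOL and the enolate closes on oxygen, so the E-olefin should give the trans oxirane with C2 R and C3 S; the electron-rich prenyl olefin is inert to this oxidant, and the acyl imidazole and the peroxy ester formed from it are active esters that the hydroxylamine converts to the Weinreb amide.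

**Step 6**
Reactants: 12 4-bromoresorcinol
Product: 13 2-bromo-5-(triisopropylsilyloxy)phenol
Conditions: TIPSCl (1.0 equiv), imidazole, CH2Cl2, 0 °C
Reagents that add atoms: chlorotriisopropylsilane, CC(C)[Si](Cl)(C(C)C)C(C)C
Why: regioselective monosilylation; the hydroxyl para to bromine is the less hindered and more nucleophilic one (the other is flanked by bromine and is more acidic), so one equivalent of the bulky silyl chloride should go to it.

**Step 7**
Reactants: 13 2-bromo-5-(triisopropylsilyloxy)phenol; 14 3-chloro-3-methylbut-1-yne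
Product: 15 [4-bromo-3-(2-methylbut-3-yn-2-yloxy)phenoxy]triisopropylsilane
Conditions: DBU, CuCl2·2H2O (cat.), MeCN, 0 °C
Reagents that add atoms: none
Why: Cu-catalysed propargylic etherification, in which the phenoxide substitutes the tertiary propargylic chloride at oxygen and should give the hindered aryl 1,1-dimethylpropargyl ether without C-alkylation.

**Step 8**
Reactants: 15 [4-bromo-3-(2-methylbut-3-yn-2-yloxy)phenoxy]triisopropylsilane
Product: 17 6-bromo-2-(3-methylbut-2-en-1-yl)-3-(triisopropylsilyloxy)phenol, via dimethylallyl ether 16 (not isolated)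
Conditions: H2 (1 atm), Pd/CaCO3 poisoned with Pb(OAc)2, quinoline, EtOAc, rt; filter, concentrate; then PhNEt2, 130 °C
Reagents that add atoms: none
Why: semihydrogenation of the alkyne over Pd/CaCO3–Pb(OAc)2 (Lindlar type) followed by aromatic Claisen rearrangement; the [3,3] shift turns the 1,1-dimethylallyl ether into a prenyl group on an ortho carbon, and because the other ortho carbon carries bromine (a shift there cannot rearomatise and reverts) the group should end on the CH between the two oxygens, while the amine solvent keeps the new ortho-prenylphenol from cyclising to a chroman.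

**Step 9**
Reactants: 11 (2R,3S)-N-methoxy-N-methyl-3-[3-(3-methylbut-2-en-1-yl)-4-(triisopropylsilyloxy)phenyl]oxirane-2-carboxamide; 17 6-bromo-2-(3-methylbut-2-en-1-yl)-3-(triisopropylsilyloxy)phenol
Product: 18 (2R,3R)-3-[6-bromo-2-(3-methylbut-2-en-1-yl)-3-(triisopropylsilyloxy)phenoxy]-2-hydroxy-N-methoxy-N-methyl-3-[3-(3-methylbut-2-en-1-yl)-4-(triisopropylsilyloxy)phenyl]propanamide
Conditions: Cs2CO3 (0.3 equiv), DMF, 50 °C
Reagents that add atoms: none
Why: base-catalysed SN2 opening of a trans-3-arylglycidic amide by a phenoxide at the benzylic carbon remote from the carbonyl, anti to the departing oxygen; inversion there sets the future C2 as R, and the untouched oxirane carbon becomes C3 (R), the anti arrangement that maps onto the 2,3-trans chromanone.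

**Step 10**
Reactants: 18 (2R,3R)-3-[6-bromo-2-(3-methylbut-2-en-1-yl)-3-(triisopropylsilyloxy)phenoxy]-2-hydroxy-N-methoxy-N-methyl-3-[3-(3-methylbut-2-en-1-yl)-4-(triisopropylsilyloxy)phenyl]propanamide
Product: 19 (2R,3R)-3-[6-bromo-2-(3-methylbut-2-en-1-yl)-3-(triisopropylsilyloxy)phenoxy]-2-(tert-butyldimethylsilyloxy)-N-methoxy-N-methyl-3-[3-(3-methylbut-2-en-1-yl)-4-(triisopropylsilyloxy)phenyl]propanamide
Conditions: TBSOTf, 2,6-lutidine, CH2Cl2, −40 → 0 °C
Reagents that add atoms: tert-butyldimethylsilyl trifluoromethanesulfonate, CC(C)(C)[Si](C)(C)OS(=O)(=O)C(F)(F)F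
Why: silyl triflate/2,6-lutidine silylation of the hindered secondary α-hydroxy amide; the ether removes the acidic hydroxyl before the organolithium step and shields the C3 hydrogen.

**Step 11**
Reactants: 19 (2R,3R)-3-[6-bromo-2-(3-methylbut-2-en-1-yl)-3-(triisopropylsilyloxy)phenoxy]-2-(tert-butyldimethylsilyloxy)-N-methoxy-N-methyl-3-[3-(3-methylbut-2-en-1-yl)-4-(triisopropylsilyloxy)phenyl]propanamide
Product: 22 (2R,3R)-3-(tert-butyldimethylsilyloxy)-8-(3-methylbut-2-en-1-yl)-2-[3-(3-methylbut-2-en-1-yl)-4-(triisopropylsilyloxy)phenyl]-7-(triisopropylsilyloxy)chroman-4-one, via aryllithium 20 (not isolated), via lithium hemiaminal 21 (not isolated)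
Conditions: t-BuLi (2.1 equiv), THF, −78 °C; then aq. NH4Cl, −78 °C → rt
Reagents that add atoms: none
Why: Two equivalents of t-BuLi exchange the bromine at C4a for lithium (the second equivalent consumes the tert-butyl bromide), and aryllithium 20 adds to the carbonyl of the N-methoxy-N-methyl amide to give the chelated lithium hemiaminal 21, which releases ketone 22 only on the cold aqueous quench. The closest known reaction type is the Parham cyclisation of ortho-bromoaryl ethers onto tethered Weinreb amides, which gives chroman-4-ones and other benzo-fused ketones. Ring C closes in the 6-exo-trig mode by formation of the C4–C4a bond. No stereocentre is formed; C2 and C3 are carried through because the ketone is masked as 21 while base is present, so neither enolisation toward C3 nor ring opening by loss of the O1 phenoxide can take place. The step needs bromine–lithium exchange to be faster than addition of t-BuLi to the amide and than removal of the C3 hydrogen (which would expel the aryloxide), and this is secured by the ether oxygen ortho to the bromine, which accelerates exchange and stabilises 20, by the bulky silyloxy group that screens the amide and the C3 hydrogen, and by the short tether that makes the ring closure fast at −78 °C. The silyloxy group of ring A is para to the lithiated carbon, so no oxygen-to-carbon silyl shift is possible, and neither prenyl olefin reacts with the organolithium.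

**Step 12**
Reactants: 22 (2R,3R)-3-(tert-butyldimethylsilyloxy)-8-(3-methylbut-2-en-1-yl)-2-[3-(3-methylbut-2-en-1-yl)-4-(triisopropylsilyloxy)phenyl]-7-(triisopropylsilyloxy)chroman-4-one
Product: 23 3-hydroxyglabrol
Conditions: TBAF, AcOH (1:1), THF, 0 °C → rt
Reagents that add atoms: none
Why: fluoride-mediated desilylation of the two aryl TIPS ethers and the secondary TBS ether; acetic acid buffers the phenoxides and the alkoxide so that the α-hydroxy ketone should be neither epimerised nor opened, and no acid strong enough to cyclise the ortho-prenylphenols is present.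

**Compound list**

1 | 4-hydroxybenzaldehyde | O=Cc1ccc(O)cc1 | starting material
2 | prenyl bromide (1-bromo-3-methylbut-2-ene) | CC(C)=CCBr | starting material
3 | 4-hydroxy-3-(3-methylbut-2-en-1-yl)benzaldehyde | CC(C)=CCc1cc(C=O)ccc1O | intermediate
4 | 3-(3-methylbut-2-en-1-yl)-4-(triisopropylsilyloxy)benzaldehyde | CC(C)=CCc1cc(C=O)ccc1O[Si](C(C)C)(C(C)C)C(C)C | intermediate
5 | malonic acid | OC(=O)CC(=O)O | starting material
6 | 2-[3-(3-methylbut-2-en-1-yl)-4-(triisopropylsilyloxy)benzylidene]malonic acid (not isolated) | CC(C)=CCc1cc(C=C(C(=O)O)C(=O)O)ccc1O[Si](C(C)C)(C(C)C)C(C)C | intermediate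
7 | (E)-3-[3-(3-methylbut-2-en-1-yl)-4-(triisopropylsilyloxy)phenyl]prop-2-enoic acid | CC(C)=CCc1cc(/C=C/C(=O)O)ccc1O[Si](C(C)C)(C(C)C)C(C)C | intermediate
8 | (E)-1-(imidazol-1-yl)-3-[3-(3-methylbut-2-en-1-yl)-4-(triisopropylsilyloxy)phenyl]prop-2-en-1-one | CC(C)=CCc1cc(/C=C/C(=O)n2ccnc2)ccc1O[Si](C(C)C)(C(C)C)C(C)C | intermediate
9 | imidazol-1-yl {(2R,3S)-3-[3-(3-methylbut-2-en-1-yl)-4-(triisopropylsilyloxy)phenyl]oxiran-2-yl} ketone (not isolated) | CC(C)=CCc1cc([C@@H]2O[C@H]2C(=O)n3ccnc3)ccc1O[Si](C(C)C)(C(C)C)C(C)C | intermediate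
10 | tert-butyl (2R,3S)-3-[3-(3-methylbut-2-en-1-yl)-4-(triisopropylsilyloxy)phenyl]oxirane-2-carboperoxoate (not isolated) | CC(C)=CCc1cc([C@@H]2O[C@H]2C(=O)OOC(C)(C)C)ccc1O[Si](C(C)C)(C(C)C)C(C)C | intermediate
11 | (2R,3S)-N-methoxy-N-methyl-3-[3-(3-methylbut-2-en-1-yl)-4-(triisopropylsilyloxy)phenyl]oxirane-2-carboxamide (trans) | CC(C)=CCc1cc([C@@H]2O[C@H]2C(=O)N(C)OC)ccc1O[Si](C(C)C)(C(C)C)C(C)C | intermediate
12 | 4-bromoresorcinol (4-bromobenzene-1,3-diol) | Oc1ccc(Br)c(O)c1 | starting material
13 | 2-bromo-5-(triisopropylsilyloxy)phenol | Oc1cc(O[Si](C(C)C)(C(C)C)C(C)C)ccc1Br | intermediate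
14 | 3-chloro-3-methylbut-1-yne | C#CC(C)(C)Cl | starting material
15 | [4-bromo-3-(2-methylbut-3-yn-2-yloxy)phenoxy]triisopropylsilane | C#CC(C)(C)Oc1cc(O[Si](C(C)C)(C(C)C)C(C)C)ccc1Br | intermediate
16 | [4-bromo-3-(2-methylbut-3-en-2-yloxy)phenoxy]triisopropylsilane (not isolated) | C=CC(C)(C)Oc1cc(O[Si](C(C)C)(C(C)C)C(C)C)ccc1Br | intermediate
17 | 6-bromo-2-(3-methylbut-2-en-1-yl)-3-(triisopropylsilyloxy)phenol | CC(C)=CCc1c(O)c(Br)ccc1O[Si](C(C)C)(C(C)C)C(C)C | intermediate
18 | (2R,3R)-3-[6-bromo-2-prenyl-3-(triisopropylsilyloxy)phenoxy]-2-hydroxy-N-methoxy-N-methyl-3-[3-prenyl-4-(triisopropylsilyloxy)phenyl]propanamide | CC(C)=CCc1cc([C@H]([C@@H](O)C(=O)N(C)OC)Oc2c(Br)ccc(O[Si](C(C)C)(C(C)C)C(C)C)c2CC=C(C)C)ccc1O[Si](C(C)C)(C(C)C)C(C)C | intermediate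
19 | (2R,3R)-3-[6-bromo-2-prenyl-3-(triisopropylsilyloxy)phenoxy]-2-(tert-butyldimethylsilyloxy)-N-methoxy-N-methyl-3-[3-prenyl-4-(triisopropylsilyloxy)phenyl]propanamide (key-step precursor) | CC(C)=CCc1cc([C@H]([C@@H](O[Si](C)(C)C(C)(C)C)C(=O)N(C)OC)Oc2c(Br)ccc(O[Si](C(C)C)(C(C)C)C(C)C)c2CC=C(C)C)ccc1O[Si](C(C)C)(C(C)C)C(C)C | intermediate
20 | aryllithium from 19, lithium in place of bromine at the future C4a (not isolated) | CC(C)=CCc1cc([C@H]([C@@H](O[Si](C)(C)C(C)(C)C)C(=O)N(C)OC)Oc2c([Li])ccc(O[Si](C(C)C)(C(C)C)C(C)C)c2CC=C(C)C)ccc1O[Si](C(C)C)(C(C)C)C(C)C | intermediate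
21 | lithium alkoxide of the cyclic C4 N-methoxy-N-methyl hemiaminal, C2 and C3 as in 22 (not isolated) | CC(C)=CCc1cc([C@H]2Oc3c(ccc(O[Si](C(C)C)(C(C)C)C(C)C)c3CC=C(C)C)C(O[Li])(N(C)OC)[C@@H]2O[Si](C)(C)C(C)(C)C)ccc1O[Si](C(C)C)(C(C)C)C(C)C | intermediate
22 | (2R,3R)-3-(tert-butyldimethylsilyloxy)-8-prenyl-2-[3-prenyl-4-(triisopropylsilyloxy)phenyl]-7-(triisopropylsilyloxy)chroman-4-one (key-step product) | CC(C)=CCc1cc([C@H]2Oc3c(ccc(O[Si](C(C)C)(C(C)C)C(C)C)c3CC=C(C)C)C(=O)[C@@H]2O[Si](C)(C)C(C)(C)C)ccc1O[Si](C(C)C)(C(C)C)C(C)C | intermediate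
23 | 3-hydroxyglabrol, (2R,3R)-3,7-dihydroxy-2-[4-hydroxy-3-(3-methylbut-2-en-1-yl)phenyl]-8-(3-methylbut-2-en-1-yl)chroman-4-one | CC(C)=CCc1cc([C@H]2Oc3c(ccc(O)c3CC=C(C)C)C(=O)[C@@H]2O)ccc1O | target

**Step count**

Total: 12 steps. Longest linear sequence: 9 steps (steps 1–5, then 9–12); the ring A branch is steps 6–8.

**Steps most likely to fail**

1. Step 9 (ether formation). The phenoxide carries two ortho substituents and may substitute slowly. That leaves time for silyl transfer between phenols and for ionisation of the electron-rich benzylic C–O bond, which would erode the configuration at the future C2 or lead to attack through carbon.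
Fallback, from 11 and 13, rejoining at 23: the prenyl group of ring A is introduced after ring closure, so the nucleophile has only one ortho substituent. Phenol 13 opens 11 under the same base catalysis to give the ring-opened alcohol F1. TBSOTf/2,6-lutidine gives the silyl ether F2, and t-BuLi at −78 °C closes ring C to the 8-unsubstituted chromanone F3. LiOAc in DMF–H2O removes only the silyl group on the 7-oxygen, which is para to the ketone and the best leaving phenoxide, to give the 7-hydroxychromanone F4. Compound 14 with DBU and CuCl2·2H2O gives the propargyl ether F5, and semihydrogenation over Pd/CaCO3–Pb(OAc)2 gives the dimethylallyl ether F6. Claisen rearrangement in PhNEt2 at 130 °C should move the prenyl group to C8, the ortho carbon favoured in 7-oxygenated chroman-4-ones, to give the 8-prenyl-7-hydroxychromanone F7. TBAF/AcOH then gives 23.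

2. Step 11 (key step). Addition of t-BuLi to the amide, or removal of the C3 hydrogen with expulsion of the aryloxide, may compete with exchange and ring closure.
Fallback, from 19, rejoining at 22: the same bond is made by transition-metal catalysis without a strong base. B2pin2, Pd(dppf)Cl2 and KOAc in dioxane at 80 °C give the pinacol boronate F8. i-Bu2AlH at −78 °C reduces the Weinreb amide to the aldehyde F9. [Rh(cod)OH]2 in dioxane–water adds the aryl–boron bond across the aldehyde (6-exo) to give the chroman-4-ol F10 as a mixture at C4. Dess–Martin periodinane with NaHCO3 then gives 22.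

3. Step 5 (asymmetric epoxidation). Conjugate addition of the peroxide to a cinnamoyl acceptor deactivated by the para silyloxy group may be slow. Conversion or enantiomeric purity would suffer, and the acyl imidazole could be lost to acyl transfer before it is epoxidised.
Fallback, from 4, rejoining at 11: the oxirane is built by C–C bond formation on the aldehyde and the enantiomers are separated. Dimethyl sulfide and 2-bromo-N-methoxy-N-methylacetamide give the sulfonium bromide F11. Its amide-stabilised ylide (KOH, EtOH, −40 °C) adds to 4 and the betaine closes to the racemic trans-glycidic Weinreb amide F12. Preparative chromatography on a chiral stationary phase gives 11.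

**Further compounds**

F1 | step 9 | (2R,3R)-3-[2-bromo-5-(triisopropylsilyloxy)phenoxy]-2-hydroxy-N-methoxy-N-methyl-3-[3-prenyl-4-(triisopropylsilyloxy)phenyl]propanamide | CC(C)=CCc1cc([C@H]([C@@H](O)C(=O)N(C)OC)Oc2cc(O[Si](C(C)C)(C(C)C)C(C)C)ccc2Br)ccc1O[Si](C(C)C)(C(C)C)C(C)C
F2 | step 9 | (2R,3R)-3-[2-bromo-5-(triisopropylsilyloxy)phenoxy]-2-(tert-butyldimethylsilyloxy)-N-methoxy-N-methyl-3-[3-prenyl-4-(triisopropylsilyloxy)phenyl]propanamide | CC(C)=CCc1cc([C@H]([C@@H](O[Si](C)(C)C(C)(C)C)C(=O)N(C)OC)Oc2cc(O[Si](C(C)C)(C(C)C)C(C)C)ccc2Br)ccc1O[Si](C(C)C)(C(C)C)C(C)C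
F3 | step 9 | (2R,3R)-3-(tert-butyldimethylsilyloxy)-2-[3-prenyl-4-(triisopropylsilyloxy)phenyl]-7-(triisopropylsilyloxy)chroman-4-one | CC(C)=CCc1cc([C@H]2Oc3cc(O[Si](C(C)C)(C(C)C)C(C)C)ccc3C(=O)[C@@H]2O[Si](C)(C)C(C)(C)C)ccc1O[Si](C(C)C)(C(C)C)C(C)C
F4 | step 9 | (2R,3R)-3-(tert-butyldimethylsilyloxy)-7-hydroxy-2-[3-prenyl-4-(triisopropylsilyloxy)phenyl]chroman-4-one | CC(C)=CCc1cc([C@H]2Oc3cc(O)ccc3C(=O)[C@@H]2O[Si](C)(C)C(C)(C)C)ccc1O[Si](C(C)C)(C(C)C)C(C)C
F5 | step 9 | (2R,3R)-3-(tert-butyldimethylsilyloxy)-7-(2-methylbut-3-yn-2-yloxy)-2-[3-prenyl-4-(triisopropylsilyloxy)phenyl]chroman-4-one | CC(C)=CCc1cc([C@H]2Oc3cc(OC(C)(C)C#C)ccc3C(=O)[C@@H]2O[Si](C)(C)C(C)(C)C)ccc1O[Si](C(C)C)(C(C)C)C(C)C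
F6 | step 9 | (2R,3R)-3-(tert-butyldimethylsilyloxy)-7-(2-methylbut-3-en-2-yloxy)-2-[3-prenyl-4-(triisopropylsilyloxy)phenyl]chroman-4-one | CC(C)=CCc1cc([C@H]2Oc3cc(OC(C)(C)C=C)ccc3C(=O)[C@@H]2O[Si](C)(C)C(C)(C)C)ccc1O[Si](C(C)C)(C(C)C)C(C)C
F7 | step 9 | (2R,3R)-3-(tert-butyldimethylsilyloxy)-7-hydroxy-8-prenyl-2-[3-prenyl-4-(triisopropylsilyloxy)phenyl]chroman-4-one | CC(C)=CCc1cc([C@H]2Oc3c(ccc(O)c3CC=C(C)C)C(=O)[C@@H]2O[Si](C)(C)C(C)(C)C)ccc1O[Si](C(C)C)(C(C)C)C(C)C
F8 | step 11 | (2R,3R)-2-(tert-butyldimethylsilyloxy)-N-methoxy-N-methyl-3-[2-prenyl-6-(4,4,5,5-tetramethyl-1,3,2-dioxaborolan-2-yl)-3-(triisopropylsilyloxy)phenoxy]-3-[3-prenyl-4-(triisopropylsilyloxy)phenyl]propanamide | CC(C)=CCc1cc([C@H]([C@@H](O[Si](C)(C)C(C)(C)C)C(=O)N(C)OC)Oc2c(B3OC(C)(C)C(C)(C)O3)ccc(O[Si](C(C)C)(C(C)C)C(C)C)c2CC=C(C)C)ccc1O[Si](C(C)C)(C(C)C)C(C)C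
F9 | step 11 | (2R,3R)-2-(tert-butyldimethylsilyloxy)-3-[2-prenyl-6-(4,4,5,5-tetramethyl-1,3,2-dioxaborolan-2-yl)-3-(triisopropylsilyloxy)phenoxy]-3-[3-prenyl-4-(triisopropylsilyloxy)phenyl]propanal | CC(C)=CCc1cc([C@H]([C@@H](O[Si](C)(C)C(C)(C)C)C=O)Oc2c(B3OC(C)(C)C(C)(C)O3)ccc(O[Si](C(C)C)(C(C)C)C(C)C)c2CC=C(C)C)ccc1O[Si](C(C)C)(C(C)C)C(C)C
F10 | step 11 | chroman-4-ol corresponding to 22, C2 and C3 arranged as in 22, both C4 epimers | CC(C)=CCc1cc([C@H]2Oc3c(ccc(O[Si](C(C)C)(C(C)C)C(C)C)c3CC=C(C)C)C(O)[C@@H]2O[Si](C)(C)C(C)(C)C)ccc1O[Si](C(C)C)(C(C)C)C(C)C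
F11 | step 5 | {2-[methoxy(methyl)amino]-2-oxoethyl}dimethylsulfonium bromide | C[S+](C)CC(=O)N(C)OC.[Br-]
F12 | step 5 | racemic trans-N-methoxy-N-methyl-3-[3-prenyl-4-(triisopropylsilyloxy)phenyl]oxirane-2-carboxamide, (2R,3S) and (2S,3R) in equal amounts | CC(C)=CCc1cc([C@@H]2O[C@H]2C(=O)N(C)OC)ccc1O[Si](C(C)C)(C(C)C)C(C)C.CC(C)=CCc1cc([C@H]2O[C@@H]2C(=O)N(C)OC)ccc1O[Si](C(C)C)(C(C)C)C(C)C
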